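## Analysis of the target

Target 27 is a hexahydroindenone: a cyclopentenone (C1, C2 ketone, C3=C3a, C7a) fused to a cyclohexane (C3a, C4 to C7, C7a), with a methyl-bearing quaternary carbon C7a at the ring fusion. The core has four stereocentres (1R, 4S, 7R, 7aS), and the formylallyl chain on C1, the acyloxy group on C4, the carboxyl on C7 and the C7a methyl all lie on one face. In the chair of the six-membered ring the methyl and the C4 oxygen are 1,3-diaxial and the carboxyl is equatorial. A fifth, remote stereocentre (6R) sits in the (2E,4E)-4,6-dimethylocta-2,4-dienoyl ester and cannot be induced from the core. Sensitive groups are the 2-substituted acrolein, the free acid, the allylic dienoate at C4 (γ to the ketone) and C1, which is enolisable next to the ketone. The difficulty is the dense functionality around a quaternary carbon flanked by two stereocentres (C1, C7) and 1,3-related to a third (C4), together with a hindered axial ester and the late release of enal and acid. The plan rests on one feature: C1 carries exactly one exocyclic carbon (the chain CH2) beside the C2 ketone, so the ring C1–C2–C3–C3a–C7a plus that carbon is a cyclohexadienone ring whose α-carbon has been pushed out of the ring, and the hydrindenone is a ring-contracted decalin derived from (R)-Wieland–Miescher ketone 1.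

## Retrosynthetic reasoning

**27 ⇒ 26.** The last bonds made are not C–C bonds. The free acid and the enal are the two most reactive groups, so both are carried masked. In 26 the acid is a tert-butyl ester and the aldehyde a diethyl acetal; one acid treatment releases both and no basic or reductive step follows the acylation.

**26 ⇒ 19 + 25.** The C4 ester C–O bond is cut next. The dienoate would not survive the peroxide, hydride, organocopper and Lewis-acid chemistry of the core, so it is attached late to the axial alcohol of 19. Acid 25 carries the stereocentre that the core cannot induce. It is traced through ester 24 and enal 23 (two E-selective carbonyl olefinations, cutting C2=C3 and C4=C5 of the acid) to aldehyde 22, alcohol 21 and the purchasable acid 20, whose stereocentre is carried over unchanged.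

**19 ⇒ 18 ⇒ 15 + 16.** With the silyl ether back on C4 (18), the chain is cut between its CH2 and the vinyl carbon. This leaves the CH2 on the ring as the terminus of an exocyclic enone (15) and the rest as a vinyl nucleophile carrying the aldehyde as an acetal, available from bromide 16. Forward, conjugate addition gives enolate 17 and protonation creates C1. The addition must occur at the methylene and not at the tetrasubstituted C3a, and C1 must end with the chain on the methyl face.

**15 ⇒ 14 ⇒ 13.** The exocyclic methylene is a reduced formyl group, which leads to triflate 14 and the hydroxymethylene ketone 13 (the enol of a β-keto aldehyde). Only C–O is exchanged for C–H, and the formyl carbon of 13 is kept as the chain CH2 of 27.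

**13 ⇒ 12 (key).** A 2-formyl ketone in a five-membered ring is the signature of an acyl shift in an α,β-epoxy ketone. Reversing the shift breaks C1–C2 of the indene and rejoins C2 to the formyl carbon, which returns into the ring. The precursor is epoxy enone 12, a decalin in which indene C2, the formyl carbon, C1, C7a, C3a and C3 are decalin C6, C7, C8, C8a, C4a and C5. The cut is placed here because it turns the awkward 1,2-arrangement of chain and ketone next to a quaternary carbon into the ordinary functionality of a cross-conjugated dienone, and because no stereocentre is at stake in the forward step. Forward, the epoxide must open at C8 and the acyl carbon must move, not hydride or a substituent of C8a.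

**12 ⇒ 11 ⇒ 9.** The epoxide goes back to the cross-conjugated dienone 11; nucleophilic epoxidation selects the disubstituted C7=C8 bond and the face away from the angular methyl. The C7=C8 bond goes back to enone 9 by dehydrogenation through its kinetic silyl dienol ether 10.

**9 ⇒ 8 ⇒ 6.** The C4–O bond is cut. The silyl ether comes from alcohol 8, and 8 from enone 6 by γ-oxygenation of the extended dienol ether 7. C4 is set here: axial attack on the dienol ether terminus places the oxygen cis to the angular methyl, as 27 requires.

**6 ⇒ 5 ⇒ 4 ⇒ 1 + 2.** Finally the bond from decalin C1 to the carboxyl carbon (C7–CO2H of 27) is cut. Ester 6 and acid 5 come from aldehyde 4, and 4 from the saturated ketone of 1 by one-carbon homologation with the ylide of 2 through enol ether 3. The quaternary stereocentre is bought with 1, and the equatorial position of the new carbon, cis to the methyl, is the thermodynamic one.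

## Alternatives that were turned down

**Alternative 1:** The cut is at C5–C6 and C7–C7a, a retro-[4+2] to the 2-silyloxydiene A1 (its inner double bond lies in a methyl-substituted five-membered ring) and the fluorinated acrylate A2.
- Key step: a cationic chiral oxazaborolidine Lewis acid activates A2, and cycloaddition gives the endo adduct A3. The cyclohexane, the quaternary C7a and the C7 ester form at once and C4 emerges as a silyl enol ether.
- For it: catalytic, enantioselective creation of the quaternary centre from simple achiral partners; the carboxyl carbon is on C7 from the start, so no homologation is needed.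
- Against it: the diene terminus that becomes C7a is fully substituted, so the cycloaddition must form a quaternary centre against steric resistance. Endo addition places the ester trans to the methyl, so C7 needs later epimerisation.
- Main weakness: A3 has a bare cyclopentane. The C2 ketone, the C3=C3a alkene and the C1 chain must all be introduced by successive oxidations starting from the C4 enol ether, followed by differentiation of two carbonyls and a stereoselective reduction at C4.
- Comparison: this plan is stronger on absolute stereocontrol by catalysis and on the first ring-forming step. It is weaker in step economy after the key step. The chosen strategy pays with a purchased stereocentre and a homologation, and in return its key step delivers the cyclopentenone with C2=O, C3=C3a, C4–O, the C7 ester and a functionalised carbon on C1 in their final places.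

**Alternative 2:** The cut is at C3a–C7a and C6–C7, an intramolecular [4+2] in which the tether C1–C2–C3 becomes the five-membered ring; the precursor is the acyclic silyloxy vinylallene enoate A4.
- Key step: on heating, the diene C3a=C4–C5=C6 of A4 adds to the tethered E-trisubstituted enoate and gives A5. The remaining allene double bond becomes C3=C3a, the E geometry becomes the cis relation of the C7 ester and C7a methyl, and either allene epimer serves because the axial chirality is lost.
- For it: the highest bond economy of all the plans. Both rings, two C–C bonds, the quaternary centre and C7 form in one step, with C2 (as ketal), C3=C3a, the C4 oxygen (as enol ether) and a C1 chain already present.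
- Against it: the difficulty moves into A4, a long, heat- and acid-sensitive polyene. Its single stereocentre (C1, next to a ketal) must be made enantiopure and must alone control the face of the dienophile. The dienophile is β,β-disubstituted, so the quaternary centre forms thermally and slowly, with ene and [2+2] pathways of the allene as competitors. Afterwards the C4 ketone must be reduced to the axial alcohol and the three-carbon chain oxidised and α-methylenated.
- Comparison: this plan is stronger in convergence and in the ring construction itself. It is weaker in precursor access and in the reliability of absolute control. The chosen route takes its absolute configuration from 1 and sets C4 and the epoxide by substrate control on a rigid bicycle, so the risk sits in one rearrangement.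

**Alternative 3:** The cut is at C3a–C4 alone; the precursor is the 4,4-disubstituted cyclopentenone A6 with an aldehyde at the end of the C7–C6–C5 tether.
- Key step: cathodic reduction at controlled potential, with a mild carbon acid as proton donor, couples the enone β-carbon C3a to the aldehyde carbon and gives the cis-fused hydroxy ketone A7 with the C4 hydroxyl cis to the methyl.
- For it: mild, reagent-free C–C bond formation that makes the C4 carbinol directly, with the C1 chain and the C7 ester already present.
- Against it: A6 already contains the quaternary centre with three different branches and the stereocentres C1 and C7, so the hardest stereochemical problem is only moved upstream. The cyclisation consumes the C3=C3a alkene, which must be restored by regioselective dehydrogenation of A7; this is a redox detour that also discards the new C3a stereocentre. Diastereocontrol at C4 depends on the folding of a radical-anion intermediate, and an allylic silyl ether and a second carbonyl must survive the cathode.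
- Comparison: on forming the C4 carbinol with the chain in place this plan is as direct as the chosen one, or more so. The chosen strategy never gives up the enone alkene, fixes C4 by a stereoelectronically controlled oxidation of a known type, and takes the quaternary centre from 1.

Key step: step 8

## Remarks before the steps

- Decalin intermediates are numbered as in 1 (C1 homologated carbon, C4 oxygenated carbon, C6 enone carbonyl, C8a quaternary carbon); hydrindenones are numbered as indenes.
- Assumption: at the enolisable C1 the epimer with the chain on the face of the angular methyl (as in 27) is taken to be the more stable one, because the other face is crowded by C7 and its equatorial carboxyl group; C1 is therefore treated as correctable by equilibration.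
- Assumption: compounds 1, 2, 16 and 20 are purchased.

## Route

Step 1
Reactants: 1 (R)-Wieland–Miescher ketone; 2 (methoxymethyl)triphenylphosphonium chloride
Product: 4 (1R,8aS)-8a-methyl-6-oxo-1,2,3,4,6,7,8,8a-octahydronaphthalene-1-carbaldehyde (formyl equatorial, cis to the angular methyl), via methyl enol ether 3 (not isolated)
Conditions: 2, KN(SiMe3)2, THF, 0 °C; 1, −78 → 0 °C; then 2 M HCl, THF, rt
Reagents that add atoms: (methoxymethyl)triphenylphosphonium chloride (2), [Cl-].COC[P+](c1ccccc1)(c1ccccc1)c1ccccc1; water, O
Why: Wittig methoxymethylenation should occur at the saturated C1 ketone, which is more electrophilic than the vinylogous enone carbonyl (the selectivity known for Wittig olefination of 1). Acid hydrolysis of 3 protonates C1 from the face away from the axial methyl and any axial aldehyde equilibrates through the enol, so the formyl group should end equatorial, cis to the methyl.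

Step 2
Reactants: 4 (1R,8aS)-8a-methyl-6-oxo-1,2,3,4,6,7,8,8a-octahydronaphthalene-1-carbaldehyde
Product: 5 (1R,8aS)-8a-methyl-6-oxo-1,2,3,4,6,7,8,8a-octahydronaphthalene-1-carboxylic acid
Conditions: NaClO2, NaH2PO4, 2-methyl-2-butene, t-BuOH/H2O, rt
Reagents that add atoms: sodium chlorite, [Na+].[O-]Cl=O
Why: Pinnick oxidation converts the aldehyde to the acid under buffered conditions that neither epimerise C1 nor touch the enone; the alkene scavenges hypochlorite.

Step 3
Reactants: 5 (1R,8aS)-8a-methyl-6-oxo-1,2,3,4,6,7,8,8a-octahydronaphthalene-1-carboxylic acid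
Product: 6 tert-butyl (1R,8aS)-8a-methyl-6-oxo-1,2,3,4,6,7,8,8a-octahydronaphthalene-1-carboxylate
Conditions: Cl3CC(=NH)OtBu, BF3·OEt2 (cat.), CH2Cl2/cyclohexane, rt
Reagents that add atoms: tert-butyl 2,2,2-trichloroacetimidate, CC(C)(C)OC(=N)C(Cl)(Cl)Cl
Why: O-alkylation of the acid by the activated imidate (tert-butyl cation transfer) avoids nucleophilic attack at the hindered carbonyl next to the quaternary carbon. The tert-butyl ester is chosen because it is inert to base, peroxide, cuprate and fluoride and can be cleaved together with the acetal at the end.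

Step 4
Reactants: 6 tert-butyl (1R,8aS)-8a-methyl-6-oxo-1,2,3,4,6,7,8,8a-octahydronaphthalene-1-carboxylate
Product: 8 tert-butyl (1R,4S,8aS)-4-hydroxy-8a-methyl-6-oxo-1,2,3,4,6,7,8,8a-octahydronaphthalene-1-carboxylate (hydroxyl axial, cis to the angular methyl), via ethyl dienol ether 7 (not isolated)
Conditions: HC(OEt)3, p-TsOH (cat.), EtOH, rt; Et3N; then mCPBA, THF/H2O, 0 °C
Reagents that add atoms: triethyl orthoformate, CCOC(OCC)OCC (ethoxy group of 7 only); mCPBA, OOC(=O)c1cccc(Cl)c1; water, O
Why: Acid-catalysed exchange gives the thermodynamic extended dienol ether 7, and the peracid attacks its electron-rich terminus C4 (γ-hydroxylation of a dienol ether, Rubottom type), after which water releases the enone. Attack should be axial, on the face of the angular methyl, because this keeps overlap with the dienol π-system in a chair-like transition state, as in the 6β-hydroxylation of steroidal 3,5-dienol ethers; this sets C4 (S).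

Step 5
Reactants: 8 tert-butyl (1R,4S,8aS)-4-hydroxy-8a-methyl-6-oxo-1,2,3,4,6,7,8,8a-octahydronaphthalene-1-carboxylate
Product: 9 tert-butyl (1R,4S,8aS)-4-[(tert-butyldimethylsilyl)oxy]-8a-methyl-6-oxo-1,2,3,4,6,7,8,8a-octahydronaphthalene-1-carboxylate
Conditions: TBSOTf, 2,6-lutidine, CH2Cl2, −78 → 0 °C
Reagents that add atoms: tert-butyldimethylsilyl trifluoromethanesulfonate, CC(C)(C)[Si](C)(C)OS(=O)(=O)C(F)(F)F
Why: The silyl triflate with a hindered base silylates even the axial secondary alcohol; the silyl ether masks C4–OH through base, peroxide, Lewis acid and cuprate.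

Step 6
Reactants: 9 tert-butyl (1R,4S,8aS)-4-[(tert-butyldimethylsilyl)oxy]-8a-methyl-6-oxo-1,2,3,4,6,7,8,8a-octahydronaphthalene-1-carboxylate
Product: 11 tert-butyl (1R,4S,8aS)-4-[(tert-butyldimethylsilyl)oxy]-8a-methyl-6-oxo-1,2,3,4,6,8a-hexahydronaphthalene-1-carboxylate (cross-conjugated dienone), via trimethylsilyl dienol ether 10 (not isolated)
Conditions: LiN(iPr)2, THF, −78 °C; Me3SiCl; then Pd(OAc)2 (1.1 equiv), MeCN, rt
Reagents that add atoms: chlorotrimethylsilane, C[Si](C)(C)Cl (supplies the silyl group of 10; no non-hydrogen atom is added to 11)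
Why: Saegusa–Ito dehydrogenation: the amide base removes the kinetic α′-proton at C7 (not the γ-proton at C4 or the hindered ester α-proton), and Pd(OAc)2 oxidises silyl dienol ether 10 to the C7=C8 enone by β-hydride elimination from the palladium enolate.

Step 7
Reactants: 11 tert-butyl (1R,4S,8aS)-4-[(tert-butyldimethylsilyl)oxy]-8a-methyl-6-oxo-1,2,3,4,6,8a-hexahydronaphthalene-1-carboxylate
Product: 12 tert-butyl (1R,4S,7S,8S,8aS)-7,8-epoxy-4-[(tert-butyldimethylsilyl)oxy]-8a-methyl-6-oxo-1,2,3,4,6,7,8,8a-octahydronaphthalene-1-carboxylate (epoxide anti to the angular methyl)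
Conditions: 30% H2O2, NaOH, MeOH, 0 °C
Reagents that add atoms: hydrogen peroxide, OO
Why: Weitz–Scheffer epoxidation: hydroperoxide adds to C8, the less substituted β-carbon of the cross-conjugated dienone (the C4a=C5 bond has a fully substituted β-carbon). It should add from the face opposite the axial methyl, silyloxy and ester groups, the selectivity known for steroidal 1,4-dien-3-ones, which sets C7 and C8.

Step 8
Reactants: 12 tert-butyl (1R,4S,7S,8S,8aS)-7,8-epoxy-4-[(tert-butyldimethylsilyl)oxy]-8a-methyl-6-oxo-1,2,3,4,6,7,8,8a-octahydronaphthalene-1-carboxylate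
Product: 13 tert-butyl (4S,7R,7aS)-4-[(tert-butyldimethylsilyl)oxy]-1-[(Z)-hydroxymethylidene]-7a-methyl-2-oxo-2,4,5,6,7,7a-hexahydro-1H-indene-7-carboxylate (chelated enol of the β-keto aldehyde)
Conditions: BF3·OEt2 (1.5 equiv), CH2Cl2, −20 → 0 °C; NaHCO3 aq
Reagents that add atoms: none
Why: BF3 binds the epoxide oxygen and the C8–O bond (β to the carbonyl, next to the quaternary carbon) lengthens, because cleavage of C7–O would place positive charge α to the ketone; as it lengthens, the acyl carbon C6 shifts from C7 to C8 on the face opposite the departing oxygen and the oxygen left on C7 becomes the formyl group, a semipinacol 1,2-acyl shift. The closest known reaction type is the Lewis-acid rearrangement of cyclic α,β-epoxy ketones to ring-contracted β-keto aldehydes (2-formylcyclopentanones from 2,3-epoxycyclohexanones), here with a secondary instead of the usual tertiary migration terminus. The cyclopentenone is not closed end to end but by this 1,2-shift: the new C6–C8 bond (C2–C1 of the indene) turns the six-membered enone ring into the five-membered one and leaves C7 as an exocyclic carbon. No stereocentre is created, since the new ring carbon C1 carries an enolised formyl group, and C4, C7 and C7a of the indene are not touched. The step needs acyl migration to win over hydride shift from C7 (which would give the 6,7-dione) and over a shift of methyl, C1 or C4a from C8a; the acyl group is the intrinsically favoured migrant in epoxy ketones, and a shift from C8a would place charge on a carbon allylic to the electron-poor enone. The C4a=C5 alkene is deactivated by conjugation and should stay in place. Low temperature and short contact are chosen to spare the tert-butyl ester and the silyl ether.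

Step 9
Reactants: 13 tert-butyl (4S,7R,7aS)-4-[(tert-butyldimethylsilyl)oxy]-1-[(Z)-hydroxymethylidene]-7a-methyl-2-oxo-2,4,5,6,7,7a-hexahydro-1H-indene-7-carboxylate
Product: 14 tert-butyl (4S,7R,7aS)-4-[(tert-butyldimethylsilyl)oxy]-7a-methyl-2-oxo-1-{[(trifluoromethanesulfonyl)oxy]methylidene}-2,4,5,6,7,7a-hexahydro-1H-indene-7-carboxylate (either alkene geometry)
Conditions: Tf2O, 2,6-lutidine, CH2Cl2, −78 °C
Reagents that add atoms: trifluoromethanesulfonic anhydride, O=S(=O)(OS(=O)(=O)C(F)(F)F)C(F)(F)F
Why: The acidic enol oxygen of the vinylogous acid is sulfonylated to a β-triflyloxy enone; the alkene geometry does not matter because it is erased in the next step.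

Step 10
Reactants: 14 tert-butyl (4S,7R,7aS)-4-[(tert-butyldimethylsilyl)oxy]-7a-methyl-2-oxo-1-{[(trifluoromethanesulfonyl)oxy]methylidene}-2,4,5,6,7,7a-hexahydro-1H-indene-7-carboxylate
Product: 15 tert-butyl (4S,7R,7aS)-4-[(tert-butyldimethylsilyl)oxy]-7a-methyl-1-methylidene-2-oxo-2,4,5,6,7,7a-hexahydro-1H-indene-7-carboxylate
Conditions: Pd(OAc)2 (5 mol %), PPh3, HCO2H, Bu3N, DMF, 50 °C
Reagents that add atoms: none
Why: Palladium-catalysed reduction of a vinyl triflate by formate: zerovalent palladium inserts into the activated C–O bond, formate replaces triflate and loses CO2, and reductive elimination of the vinyl hydride gives the exocyclic methylene. The product is a reactive cross-conjugated acceptor and is used at once.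

Step 11
Reactants: 15 tert-butyl (4S,7R,7aS)-4-[(tert-butyldimethylsilyl)oxy]-7a-methyl-1-methylidene-2-oxo-2,4,5,6,7,7a-hexahydro-1H-indene-7-carboxylate; 16 2-bromo-3,3-diethoxyprop-1-ene
Product: 18 tert-butyl (1R,4S,7R,7aS)-4-[(tert-butyldimethylsilyl)oxy]-1-[2-(diethoxymethyl)prop-2-en-1-yl]-7a-methyl-2-oxo-2,4,5,6,7,7a-hexahydro-1H-indene-7-carboxylate (chain cis to the 7a-methyl), via lithium enolate 17 (not isolated)
Conditions: 16, t-BuLi, Et2O, −78 °C; CuBr·SMe2, −78 → −40 °C; 15, THF, −78 °C; NH4Cl aq (DBU, CH2Cl2, rt, if the epimers need equilibrating)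
Reagents that add atoms: 2-bromo-3,3-diethoxyprop-1-ene (16), C=C(Br)C(OCC)OCC
Why: Bromine–lithium exchange gives the α-lithiated acrolein acetal, which as its Gilman cuprate adds 1,4 to the unhindered exocyclic methylene and not to the tetrasubstituted C3a (cuprate conjugate addition to an α-methylene ketone). Enolate 17 is protonated at C1, and the 1R epimer with the chain on the methyl face, which avoids C7 and its equatorial ester on the other face, is expected directly or after brief base equilibration of this enolisable centre.

Step 12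
Reactants: 18 tert-butyl (1R,4S,7R,7aS)-4-[(tert-butyldimethylsilyl)oxy]-1-[2-(diethoxymethyl)prop-2-en-1-yl]-7a-methyl-2-oxo-2,4,5,6,7,7a-hexahydro-1H-indene-7-carboxylate
Product: 19 tert-butyl (1R,4S,7R,7aS)-1-[2-(diethoxymethyl)prop-2-en-1-yl]-4-hydroxy-7a-methyl-2-oxo-2,4,5,6,7,7a-hexahydro-1H-indene-7-carboxylate
Conditions: Bu4NF, AcOH, THF, 0 °C → rt
Reagents that add atoms: none
Why: Fluoride cleaves the Si–O bond; buffering with acetic acid keeps the medium from enolising toward C4, and acetal and tert-butyl ester are inert to fluoride.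

Step 13
Reactants: 20 (R)-2-methylbutanoic acid
Product: 21 (R)-2-methylbutan-1-ol
Conditions: LiAlH4, Et2O, 0 °C → reflux; aqueous NaOH work-up
Reagents that add atoms: none
Why: Hydride reduction of the acid to the primary alcohol does not touch the stereocentre.

Step 14
Reactants: 21 (R)-2-methylbutan-1-ol
Product: 23 (2E,4R)-2,4-dimethylhex-2-enal, via (R)-2-methylbutanal 22 (not isolated)
Conditions: DMP, CH2Cl2, 0 °C → rt; then Ph3P=C(CH3)CHO, 40 °C
Reagents that add atoms: 2-(triphenyl-λ5-phosphanylidene)propanal, CC(C=O)=P(c1ccccc1)(c1ccccc1)c1ccccc1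
Why: Periodinane oxidation gives the volatile, configurationally labile aldehyde 22, which is trapped in the same flask by the stabilised formyl ylide (Wittig olefination); the stabilised ylide gives the E-alkene and the near-neutral medium spares the α-stereocentre.

Step 15
Reactants: 23 (2E,4R)-2,4-dimethylhex-2-enal
Product: 24 ethyl (2E,4E,6R)-4,6-dimethylocta-2,4-dienoate
Conditions: (EtO)2P(O)CH2CO2Et, NaH, THF, 0 °C → rt
Reagents that add atoms: triethyl phosphonoacetate, CCOC(=O)CP(=O)(OCC)OCC
Why: Horner–Wadsworth–Emmons olefination of the enal with the stabilised phosphonate anion should give the 2E-dienoate.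

Step 16
Reactants: 24 ethyl (2E,4E,6R)-4,6-dimethylocta-2,4-dienoate
Product: 25 (2E,4E,6R)-4,6-dimethylocta-2,4-dienoic acid
Conditions: LiOH, THF/MeOH/H2O, rt; then 1 M HCl
Reagents that add atoms: lithium hydroxide, [Li+].[OH-]
Why: Saponification of the ethyl ester; the stereocentre is not α to a carbonyl and is not at risk.

Step 17
Reactants: 19 tert-butyl (1R,4S,7R,7aS)-1-[2-(diethoxymethyl)prop-2-en-1-yl]-4-hydroxy-7a-methyl-2-oxo-2,4,5,6,7,7a-hexahydro-1H-indene-7-carboxylate; 25 (2E,4E,6R)-4,6-dimethylocta-2,4-dienoic acid
Product: 26 tert-butyl (1R,4S,7R,7aS)-1-[2-(diethoxymethyl)prop-2-en-1-yl]-4-{[(2E,4E,6R)-4,6-dimethylocta-2,4-dienoyl]oxy}-7a-methyl-2-oxo-2,4,5,6,7,7a-hexahydro-1H-indene-7-carboxylate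
Conditions: 25, 2,4,6-Cl3C6H2COCl, Et3N, toluene, rt; then 19, DMAP, rt
Reagents that add atoms: (2E,4E,6R)-4,6-dimethylocta-2,4-dienoic acid (25), OC(=O)/C=C/C(C)=C/[C@H](C)CC
Why: Yamaguchi esterification: DMAP attacks the mixed anhydride at the dienoyl carbonyl and the acylpyridinium acylates even the axial allylic C4 alcohol, with retention at C4; no basic or reductive step follows.

Step 18
Reactants: 26 tert-butyl (1R,4S,7R,7aS)-1-[2-(diethoxymethyl)prop-2-en-1-yl]-4-{[(2E,4E,6R)-4,6-dimethylocta-2,4-dienoyl]oxy}-7a-methyl-2-oxo-2,4,5,6,7,7a-hexahydro-1H-indene-7-carboxylate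
Product: 27 (1R,4S,7R,7aS)-4-{[(2E,4E,6R)-4,6-dimethylocta-2,4-dienoyl]oxy}-1-(2-formylprop-2-en-1-yl)-7a-methyl-2-oxo-2,4,5,6,7,7a-hexahydro-1H-indene-7-carboxylic acid (CNP0302671.3)
Conditions: CF3CO2H/CH2Cl2/H2O, 0 °C → rt
Reagents that add atoms: water, O
Why: Acidolysis: the tert-butyl ester ionises to the acid and isobutene, and the acetal hydrolyses to the enal through an allyl-stabilised oxocarbenium ion. The secondary allylic dienoate should not ionise because its cation would be conjugated to the electron-poor enone, and C1 keeps its favoured configuration.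

## Compound list

1 | (R)-Wieland–Miescher ketone, (8aR)-8a-methyl-3,4,8,8a-tetrahydronaphthalene-1,6(2H,7H)-dione | C[C@@]12CCC(=O)C=C1CCCC2=O | starting material
2 | (methoxymethyl)triphenylphosphonium chloride | [Cl-].COC[P+](c1ccccc1)(c1ccccc1)c1ccccc1 | starting material
3 | (8aR)-1-(methoxymethylidene)-8a-methyl-1,2,3,4,8,8a-hexahydronaphthalen-6(7H)-one (E/Z mixture) | O=C1C=C2CCCC(=COC)[C@]2(C)CC1 | intermediate
4 | (1R,8aS)-8a-methyl-6-oxo-1,2,3,4,6,7,8,8a-octahydronaphthalene-1-carbaldehyde | O=C1C=C2CCC[C@@H](C=O)[C@]2(C)CC1 | intermediate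
5 | (1R,8aS)-8a-methyl-6-oxo-1,2,3,4,6,7,8,8a-octahydronaphthalene-1-carboxylic acid | O=C1C=C2CCC[C@@H](C(=O)O)[C@]2(C)CC1 | intermediate
6 | tert-butyl (1R,8aS)-8a-methyl-6-oxo-1,2,3,4,6,7,8,8a-octahydronaphthalene-1-carboxylate | O=C1C=C2CCC[C@@H](C(=O)OC(C)(C)C)[C@]2(C)CC1 | intermediate
7 | tert-butyl (1R,8aS)-6-ethoxy-8a-methyl-1,2,3,7,8,8a-hexahydronaphthalene-1-carboxylate | CCOC1=CC2=CCC[C@@H](C(=O)OC(C)(C)C)[C@]2(C)CC1 | intermediate
8 | tert-butyl (1R,4S,8aS)-4-hydroxy-8a-methyl-6-oxo-1,2,3,4,6,7,8,8a-octahydronaphthalene-1-carboxylate | O=C1C=C2[C@@H](O)CC[C@@H](C(=O)OC(C)(C)C)[C@]2(C)CC1 | intermediate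
9 | tert-butyl (1R,4S,8aS)-4-[(tert-butyldimethylsilyl)oxy]-8a-methyl-6-oxo-1,2,3,4,6,7,8,8a-octahydronaphthalene-1-carboxylate | O=C1C=C2[C@@H](O[Si](C)(C)C(C)(C)C)CC[C@@H](C(=O)OC(C)(C)C)[C@]2(C)CC1 | intermediate
10 | tert-butyl (1R,4S,8aS)-4-[(tert-butyldimethylsilyl)oxy]-8a-methyl-6-[(trimethylsilyl)oxy]-1,2,3,4,8,8a-hexahydronaphthalene-1-carboxylate | C[Si](C)(C)OC=1C=C2[C@@H](O[Si](C)(C)C(C)(C)C)CC[C@@H](C(=O)OC(C)(C)C)[C@]2(C)CC=1 | intermediate
11 | tert-butyl (1R,4S,8aS)-4-[(tert-butyldimethylsilyl)oxy]-8a-methyl-6-oxo-1,2,3,4,6,8a-hexahydronaphthalene-1-carboxylate | O=C1C=C2[C@@H](O[Si](C)(C)C(C)(C)C)CC[C@@H](C(=O)OC(C)(C)C)[C@]2(C)C=C1 | intermediate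
12 | tert-butyl (1R,4S,7S,8S,8aS)-7,8-epoxy-4-[(tert-butyldimethylsilyl)oxy]-8a-methyl-6-oxo-1,2,3,4,6,7,8,8a-octahydronaphthalene-1-carboxylate (epoxide anti to the methyl) | O=C1C=C2[C@@H](O[Si](C)(C)C(C)(C)C)CC[C@@H](C(=O)OC(C)(C)C)[C@]2(C)[C@@H]3O[C@H]13 | intermediate
13 | tert-butyl (4S,7R,7aS)-4-[(tert-butyldimethylsilyl)oxy]-1-[(Z)-hydroxymethylidene]-7a-methyl-2-oxo-2,4,5,6,7,7a-hexahydro-1H-indene-7-carboxylate | O/C=C1\C(=O)C=C2[C@@H](O[Si](C)(C)C(C)(C)C)CC[C@@H](C(=O)OC(C)(C)C)[C@@]21C | intermediate
14 | tert-butyl (4S,7R,7aS)-4-[(tert-butyldimethylsilyl)oxy]-7a-methyl-2-oxo-1-{[(trifluoromethanesulfonyl)oxy]methylidene}-2,4,5,6,7,7a-hexahydro-1H-indene-7-carboxylate (either alkene geometry) | FC(F)(F)S(=O)(=O)OC=C1C(=O)C=C2[C@@H](O[Si](C)(C)C(C)(C)C)CC[C@@H](C(=O)OC(C)(C)C)[C@@]21C | intermediate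
15 | tert-butyl (4S,7R,7aS)-4-[(tert-butyldimethylsilyl)oxy]-7a-methyl-1-methylidene-2-oxo-2,4,5,6,7,7a-hexahydro-1H-indene-7-carboxylate | C=C1C(=O)C=C2[C@@H](O[Si](C)(C)C(C)(C)C)CC[C@@H](C(=O)OC(C)(C)C)[C@@]21C | intermediate
16 | 2-bromo-3,3-diethoxyprop-1-ene | C=C(Br)C(OCC)OCC | starting material
17 | lithium (4S,7R,7aS)-7-(tert-butoxycarbonyl)-4-[(tert-butyldimethylsilyl)oxy]-1-[2-(diethoxymethyl)prop-2-en-1-yl]-7a-methyl-5,6,7,7a-tetrahydro-4H-inden-2-olate | C=C(C(OCC)OCC)CC1=C([O-])C=C2[C@@H](O[Si](C)(C)C(C)(C)C)CC[C@@H](C(=O)OC(C)(C)C)[C@@]21C.[Li+] | intermediate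
18 | tert-butyl (1R,4S,7R,7aS)-4-[(tert-butyldimethylsilyl)oxy]-1-[2-(diethoxymethyl)prop-2-en-1-yl]-7a-methyl-2-oxo-2,4,5,6,7,7a-hexahydro-1H-indene-7-carboxylate | C=C(C(OCC)OCC)C[C@H]1C(=O)C=C2[C@@H](O[Si](C)(C)C(C)(C)C)CC[C@@H](C(=O)OC(C)(C)C)[C@@]21C | intermediate
19 | tert-butyl (1R,4S,7R,7aS)-1-[2-(diethoxymethyl)prop-2-en-1-yl]-4-hydroxy-7a-methyl-2-oxo-2,4,5,6,7,7a-hexahydro-1H-indene-7-carboxylate | C=C(C(OCC)OCC)C[C@H]1C(=O)C=C2[C@@H](O)CC[C@@H](C(=O)OC(C)(C)C)[C@@]21C | intermediate
20 | (R)-2-methylbutanoic acid | CC[C@@H](C)C(=O)O | starting material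
21 | (R)-2-methylbutan-1-ol | CC[C@@H](C)CO | intermediate
22 | (R)-2-methylbutanal | CC[C@@H](C)C=O | intermediate
23 | (2E,4R)-2,4-dimethylhex-2-enal | CC[C@@H](C)/C=C(\C)C=O | intermediate
24 | ethyl (2E,4E,6R)-4,6-dimethylocta-2,4-dienoate | CCOC(=O)/C=C/C(C)=C/[C@H](C)CC | intermediate
25 | (2E,4E,6R)-4,6-dimethylocta-2,4-dienoic acid | OC(=O)/C=C/C(C)=C/[C@H](C)CC | intermediate
26 | tert-butyl (1R,4S,7R,7aS)-1-[2-(diethoxymethyl)prop-2-en-1-yl]-4-{[(2E,4E,6R)-4,6-dimethylocta-2,4-dienoyl]oxy}-7a-methyl-2-oxo-2,4,5,6,7,7a-hexahydro-1H-indene-7-carboxylate | C=C(C(OCC)OCC)C[C@H]1C(=O)C=C2[C@@H](OC(=O)/C=C/C(C)=C/[C@H](C)CC)CC[C@@H](C(=O)OC(C)(C)C)[C@@]21C | intermediate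
27 | (1R,4S,7R,7aS)-4-{[(2E,4E,6R)-4,6-dimethylocta-2,4-dienoyl]oxy}-1-(2-formylprop-2-en-1-yl)-7a-methyl-2-oxo-2,4,5,6,7,7a-hexahydro-1H-indene-7-carboxylic acid | C=C(C=O)C[C@H]1C(=O)C=C2[C@@H](OC(=O)/C=C/C(C)=C/[C@H](C)CC)CC[C@@H](C(=O)O)[C@@]21C | target

## Step count and least certain steps

Total: 18 steps. Longest linear sequence: 14 steps (steps 1–12, 17 and 18, from 1); the side-chain acid takes 4 steps (13–16) before the convergent esterification.

**Step 8 (key step).** The acyl shift may be outrun by hydride migration from C7 (giving the 6,7-dione as its enol) or by attack of the C1 ester carbonyl on C8 with loss of the tert-butyl group (lactonisation). The reason is that the migration terminus is secondary and next to a quaternary carbon, so the C8–O bond ionises reluctantly and normally uncompetitive pathways get time. Prolonged contact with BF3 would also erode the tert-butyl ester and the silyl ether.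

Fallback (contraction by extrusion of one carbon and its re-addition, the known route to A-nor steroids), setting out from 9 and rejoining at 15:
- Through silyl dienol ether 10, Rubottom oxidation with mCPBA gives the 7-hydroxy ketone F1.
- DMP oxidation gives the 6,7-dione as its enol, the diosphenol F2.
- Benzilic acid rearrangement (KOH, aqueous propanol, heat) contracts the ring to the α-hydroxy acid F3; both migration modes give the same constitution.
- Oxidative decarboxylation with Pb(OAc)4 gives the cyclopentenone F4.
- The kinetic enolate of F4 (LiN(iPr)2) is aminomethylated with dimethylmethylideneammonium iodide to the Mannich base F5; N-methylation (MeI) and elimination (NaHCO3) give 15.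

This path is one operation longer than steps 6–10.

**Step 10.** The newly formed methylene dienone may suffer conjugate reduction by palladium hydride, or amine addition and oligomerisation, because it is an unhindered cross-conjugated acceptor held under warm, basic conditions. Fallback, setting out from 13 and rejoining at 15: deformylative methylenation with aqueous formaldehyde and K2CO3 in THF. The enolate of the β-keto aldehyde is hydroxymethylated at C1 and the formyl group leaves as formate with loss of water, which gives 15 directly and by-passes 14. The exocyclic carbon then comes from formaldehyde and the extruded carbon is sacrificed. No compound outside the list is made (F0).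

**Step 11.** Three things may go wrong: decomposition of the α-lithiated acetal (loss of lithium ethoxide) before transmetallation, oligomerisation of 15 under the basic conditions, and poor facial selectivity when enolate 17 is protonated. Fallback (enolate alkylation in place of conjugate addition), setting out from 13 and rejoining at 18: C-alkylation of the β-keto aldehyde with 2-(bromomethyl)-3,3-diethoxyprop-1-ene (K2CO3, acetone) gives the 1-formyl-1-alkyl ketone F6. Deformylation (K2CO3, MeOH, retro-Claisen) releases the C1 enolate, which is protonated under equilibrating conditions to 18. Steps 9 and 10 are then not needed.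

**Step 4.** Facial selectivity in the attack of the peracid on dienol ether 7 may be insufficient (equatorial attack gives the C4 epimer), or the product may be over-oxidised, because the favoured axial face is also the face of the angular methyl.

Fallback (the other epimer made on purpose and inverted), setting out from 6 and rejoining at 8:
- Ketalisation with ethylene glycol, during which the alkene moves to C4=C4a, gives the ketal F7.
- mCPBA epoxidises F7 anti to the methyl to give the epoxy ketal F8.
- Dilute aqueous acid removes the ketal, and the freed ketone opens the epoxide by β-elimination to the equatorial alcohol F9.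
- Mitsunobu inversion with 4-nitrobenzoic acid gives the axial 4-nitrobenzoate F10, and methanolysis (K2CO3, MeOH) gives 8.

## Further compounds

F1 | step 8 | tert-butyl (1R,4S,8aS)-4-[(tert-butyldimethylsilyl)oxy]-7-hydroxy-8a-methyl-6-oxo-1,2,3,4,6,7,8,8a-octahydronaphthalene-1-carboxylate (C7 epimers) | O=C1C=C2[C@@H](O[Si](C)(C)C(C)(C)C)CC[C@@H](C(=O)OC(C)(C)C)[C@]2(C)CC1O
F2 | step 8 | tert-butyl (1R,4S,8aS)-4-[(tert-butyldimethylsilyl)oxy]-7-hydroxy-8a-methyl-6-oxo-1,2,3,4,6,8a-hexahydronaphthalene-1-carboxylate (diosphenol) | O=C1C=C2[C@@H](O[Si](C)(C)C(C)(C)C)CC[C@@H](C(=O)OC(C)(C)C)[C@]2(C)C=C1O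
F3 | step 8 | (4S,7R,7aS)-7-(tert-butoxycarbonyl)-4-[(tert-butyldimethylsilyl)oxy]-2-hydroxy-7a-methyl-2,4,5,6,7,7a-hexahydro-1H-indene-2-carboxylic acid (C2 epimers) | OC(=O)C1(O)C=C2[C@@H](O[Si](C)(C)C(C)(C)C)CC[C@@H](C(=O)OC(C)(C)C)[C@]2(C)C1
F4 | step 8 | tert-butyl (4S,7R,7aS)-4-[(tert-butyldimethylsilyl)oxy]-7a-methyl-2-oxo-2,4,5,6,7,7a-hexahydro-1H-indene-7-carboxylate | O=C1C=C2[C@@H](O[Si](C)(C)C(C)(C)C)CC[C@@H](C(=O)OC(C)(C)C)[C@]2(C)C1
F5 | step 8 | tert-butyl (4S,7R,7aS)-4-[(tert-butyldimethylsilyl)oxy]-1-[(dimethylamino)methyl]-7a-methyl-2-oxo-2,4,5,6,7,7a-hexahydro-1H-indene-7-carboxylate (C1 epimers) | CN(C)CC1C(=O)C=C2[C@@H](O[Si](C)(C)C(C)(C)C)CC[C@@H](C(=O)OC(C)(C)C)[C@@]21C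
F0 | step 10 | none | none
F6 | step 11 | tert-butyl (4S,7R,7aS)-4-[(tert-butyldimethylsilyl)oxy]-1-[2-(diethoxymethyl)prop-2-en-1-yl]-1-formyl-7a-methyl-2-oxo-2,4,5,6,7,7a-hexahydro-1H-indene-7-carboxylate (C1 epimers) | C=C(C(OCC)OCC)CC1(C=O)C(=O)C=C2[C@@H](O[Si](C)(C)C(C)(C)C)CC[C@@H](C(=O)OC(C)(C)C)[C@@]21C
F7 | step 4 | tert-butyl (1R,8aS)-6,6-(ethylenedioxy)-8a-methyl-1,2,3,5,6,7,8,8a-octahydronaphthalene-1-carboxylate | C1COC2(O1)CC3=CCC[C@@H](C(=O)OC(C)(C)C)[C@]3(C)CC2
F8 | step 4 | tert-butyl 4,4a-epoxy-6,6-(ethylenedioxy)-8a-methyldecahydronaphthalene-1-carboxylate (epoxide anti to the 8a-methyl, other centres as in F7) | C1COC2(O1)C[C@@]34O[C@@H]3CC[C@@H](C(=O)OC(C)(C)C)[C@]4(C)CC2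
F9 | step 4 | tert-butyl (1R,4R,8aS)-4-hydroxy-8a-methyl-6-oxo-1,2,3,4,6,7,8,8a-octahydronaphthalene-1-carboxylate (C4 epimer of 8) | O=C1C=C2[C@H](O)CC[C@@H](C(=O)OC(C)(C)C)[C@]2(C)CC1
F10 | step 4 | tert-butyl (1R,4S,8aS)-8a-methyl-4-[(4-nitrobenzoyl)oxy]-6-oxo-1,2,3,4,6,7,8,8a-octahydronaphthalene-1-carboxylate | O=C1C=C2[C@@H](OC(=O)c3ccc(cc3)[N+](=O)[O-])CC[C@@H](C(=O)OC(C)(C)C)[C@]2(C)CC1
A1 | alternative 1 | triisopropyl{[1-(2-methylcyclopent-1-en-1-yl)ethenyl]oxy}silane | C=C(O[Si](C(C)C)(C(C)C)C(C)C)C1=C(C)CCC1
A2 | alternative 1 | 2,2,2-trifluoroethyl prop-2-enoate | C=CC(=O)OCC(F)(F)F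
A3 | alternative 1 | 2,2,2-trifluoroethyl 7a-methyl-4-[(triisopropylsilyl)oxy]-2,3,5,6,7,7a-hexahydro-1H-indene-7-carboxylate (endo adduct, C7 epimeric to 27) | C1CCC2=C(O[Si](C(C)C)(C(C)C)C(C)C)CC[C@H](C(=O)OCC(F)(F)F)[C@@]21C
A4 | alternative 2 | tert-butyl (2E)-4-[3-(tert-butyldimethylsilyloxy)propyl]-5,5-(ethylenedioxy)-3-methyl-8-[(triethylsilyl)oxy]deca-2,6,7,9-tetraenoate (either allene epimer) | CC(C)(C)[Si](C)(C)OCCC[C@@H](C1(OCCO1)C=C=C(O[Si](CC)(CC)CC)C=C)/C(C)=C/C(=O)OC(C)(C)C
A5 | alternative 2 | tert-butyl 1-[3-(tert-butyldimethylsilyloxy)propyl]-2,2-(ethylenedioxy)-7a-methyl-4-[(triethylsilyl)oxy]-2,6,7,7a-tetrahydro-1H-indene-7-carboxylate | CC(C)(C)[Si](C)(C)OCCC[C@H]1C2(OCCO2)C=C2C(O[Si](CC)(CC)CC)=CC[C@@H](C(=O)OC(C)(C)C)[C@@]21C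
A6 | alternative 3 | tert-butyl 2-{1-methyl-4-oxo-5-[2-(tert-butyldimethylsilyloxymethyl)prop-2-en-1-yl]cyclopent-2-en-1-yl}-5-oxopentanoate | C=C(CO[Si](C)(C)C(C)(C)C)C[C@H]1C(=O)C=C[C@]1(C)[C@@H](CCC=O)C(=O)OC(C)(C)C
A7 | alternative 3 | tert-butyl 4-hydroxy-7a-methyl-2-oxo-1-[2-(tert-butyldimethylsilyloxymethyl)prop-2-en-1-yl]octahydro-1H-indene-7-carboxylate (cis-fused, hydroxyl cis to the methyl) | C=C(CO[Si](C)(C)C(C)(C)C)C[C@H]1C(=O)C[C@@H]2[C@@H](O)CC[C@@H](C(=O)OC(C)(C)C)[C@@]21C
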